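**Retrosynthetic overview**
1. Target 22 comes from oxocene diol 19. The two acetates are put on, and the C6 silyl ether is replaced by chloride with inversion.
2. Diol 19 comes from bridged ketal 16. The smallest rings of 16 are a dihydropyran and a 1,3-dioxane that share O9. Reductive cleavage of C13–O9 enlarges the dioxane (6 atoms) to the oxocene (8 atoms).
3. Order of rings: furan (bought), then pyranone (Achmatowicz), then 1,3-dioxane (ketalisation), then oxocene. A dioxaborolane exists only during the key step.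
4. Furan diol 13 comes from an aldol of 2-acetyl-5-ethylfuran 11 with the malate-derived aldehyde 9, followed by a 1,3-anti reduction.
5. Enabling feature: the Z-C11=C12 bond between O-bearing C10 and C13 is an oxidised 2,5-disubstituted furan. The oxygens on C7 and C9 are 1,3-related through C8, so both can sit on C13. The C10 oxygen is vicinal to O9 and can clamp a boron onto it.

Key step: step 14

Remark: locants C1–C15 run from the alkyne CH (C1) through CHCl (C6), the ether carbons (C7, C13) and the acetoxy carbons (C9, C10) to the ethyl CH3 (C15). The target is read as 3E,11Z,6R,7R,9R,10R,13R.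

Step 1
Reactants: 1 dimethyl (S)-malate
Product: 2 methyl (S)-3,4-dihydroxybutanoate
Conditions: BH3·SMe2, cat. NaBH4, THF, 0 °C to rt; MeOH quench
Reagents that add atoms: none
Why: Hydroxyl-directed borane reduction, in which the oxyborane formed at the free OH reduces only the neighbouring ester and leaves the stereocentre (later C6) untouched.

Step 2
Reactants: 2 methyl (S)-3,4-dihydroxybutanoate
Product: 3 methyl (S)-3,4-bis[(tert-butyldimethylsilyl)oxy]butanoate
Conditions: TBSCl, imidazole, DMF, rt
Reagents that add atoms: tert-butyldimethylsilyl chloride, CC(C)(C)[Si](C)(C)Cl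
Why: Standard imidazole-promoted silylation of both hydroxyls, which also prevents lactonisation.

Step 3
Reactants: 3 methyl (S)-3,4-bis[(tert-butyldimethylsilyl)oxy]butanoate
Product: 4 (S)-3,4-bis[(tert-butyldimethylsilyl)oxy]butanal
Conditions: DIBAL-H, CH2Cl2, −78 °C; Rochelle salt
Reagents that add atoms: none
Why: Partial DIBAL reduction of an ester, where the tetrahedral aluminium hemiacetal survives at −78 °C and gives the aldehyde on work-up.

Step 4
Reactants: 5 3-bromo-1-(trimethylsilyl)prop-1-yne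
Product: 6 diethyl [3-(trimethylsilyl)prop-2-yn-1-yl]phosphonate
Conditions: P(OEt)3, neat, 140 °C
Reagents that add atoms: triethyl phosphite, CCOP(OCC)OCC
Why: Michaelis–Arbuzov reaction of a reactive propargylic bromide.

Step 5
Reactants: 4 (S)-3,4-bis[(tert-butyldimethylsilyl)oxy]butanal; 6 diethyl [3-(trimethylsilyl)prop-2-yn-1-yl]phosphonate
Product: 7 (2S,4E)-1,2-bis[(tert-butyldimethylsilyl)oxy]-7-(trimethylsilyl)hept-4-en-6-yne
Conditions: 6, LiHMDS, THF, −78 °C; then 4, −78 to 0 °C
Reagents that add atoms: none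
Why: Horner–Wadsworth–Emmons olefination with the propargyl phosphonate should give the E-enyne (C3=C4).

Step 6
Reactants: 7 (2S,4E)-1,2-bis[(tert-butyldimethylsilyl)oxy]-7-(trimethylsilyl)hept-4-en-6-yne
Product: 8 (2S,4E)-2-[(tert-butyldimethylsilyl)oxy]-7-(trimethylsilyl)hept-4-en-6-yn-1-ol
Conditions: cat. CSA, MeOH/CH2Cl2, 0 °C
Reagents that add atoms: none
Why: Acid-catalysed methanolysis cleaves the less hindered primary silyl ether first and spares the secondary TBS ether and the alkynyl silane.

Step 7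
Reactants: 8 (2S,4E)-2-[(tert-butyldimethylsilyl)oxy]-7-(trimethylsilyl)hept-4-en-6-yn-1-ol
Product: 9 (2S,4E)-2-[(tert-butyldimethylsilyl)oxy]-7-(trimethylsilyl)hept-4-en-6-ynal
Conditions: Dess–Martin periodinane, CH2Cl2, 0 °C to rt
Reagents that add atoms: none
Why: Dess–Martin oxidation is non-basic, so the α-silyloxy stereocentre (C6) should not epimerise.

Step 8
Reactants: 10 2-ethylfuran
Product: 11 1-(5-ethylfuran-2-yl)ethan-1-one
Conditions: Ac2O, cat. H3PO4, 50 °C
Reagents that add atoms: acetic anhydride, CC(=O)OC(C)=O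
Why: Friedel–Crafts acylation takes place at the only free α-position of the furan.

Step 9
Reactants: 9 (2S,4E)-2-[(tert-butyldimethylsilyl)oxy]-7-(trimethylsilyl)hept-4-en-6-ynal; 11 1-(5-ethylfuran-2-yl)ethan-1-one
Product: 12 (3R,4S,6E)-4-[(tert-butyldimethylsilyl)oxy]-1-(5-ethylfuran-2-yl)-3-hydroxy-9-(trimethylsilyl)non-6-en-8-yn-1-one
Conditions: 11, LDA, THF, −78 °C; then 9, −78 °C; AcOH quench
Reagents that add atoms: none
Why: Lithium enolate aldol addition, where polar Felkin–Anh (Cornforth) control by the non-chelating α-OTBS group should favour the 6,7-anti adduct and set C7 as R.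

Step 10
Reactants: 12 (3R,4S,6E)-4-[(tert-butyldimethylsilyl)oxy]-1-(5-ethylfuran-2-yl)-3-hydroxy-9-(trimethylsilyl)non-6-en-8-yn-1-one
Product: 13 (1R,3R,4S,6E)-4-[(tert-butyldimethylsilyl)oxy]-1-(5-ethylfuran-2-yl)-9-(trimethylsilyl)non-6-en-8-yne-1,3-diol
Conditions: Me4NBH(OAc)3, MeCN/AcOH, −30 °C
Reagents that add atoms: none
Why: Evans–Saksena reduction, where the C7 hydroxyl binds boron and delivers hydride internally to give the 1,3-anti diol (C9 R).

Step 11
Reactants: 13 (1R,3R,4S,6E)-4-[(tert-butyldimethylsilyl)oxy]-1-(5-ethylfuran-2-yl)-9-(trimethylsilyl)non-6-en-8-yne-1,3-diol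
Product: 14 (2R)-6-ethyl-6-hydroxy-2-[(2R,3S,5E)-3-[(tert-butyldimethylsilyl)oxy]-2-hydroxy-8-(trimethylsilyl)oct-5-en-7-yn-1-yl]-2H-pyran-3(6H)-one (hemiketal, both anomers)
Conditions: NBS, NaHCO3, THF/H2O, 0 °C
Reagents that add atoms: water, O
Why: Achmatowicz rearrangement, in which the electron-rich furan is oxidised far faster than the silyl-capped enyne and the furfuryl C9 hydroxyl closes the pyranone, so the Z-C11=C12 bond and the C10 and C13 oxygenation come from the furan.

Step 12
Reactants: 14 Achmatowicz hemiketal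
Product: 15 1-ethyl-3-[(1S,3E)-1-[(tert-butyldimethylsilyl)oxy]-6-(trimethylsilyl)hex-3-en-5-yn-1-yl]-2,9-dioxabicyclo[3.3.1]non-7-en-6-one (C6 S, C7 R, C9 R; side chain equatorial on the dioxane; C13 fixed by the bridge)
Conditions: cat. CSA, 4 Å MS, CH2Cl2, rt
Reagents that add atoms: none
Why: Acid-catalysed bicycloketalisation, where the C7 hydroxyl adds to the pyranyl oxocarbenium ion to close the six-membered 1,3-dioxane, the bridge dictates C13, and the anti-1,3-diol places the side chain equatorial.

Step 13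
Reactants: 15 bridged enone ketal
Product: 16 1-ethyl-3-[(1S,3E)-1-[(tert-butyldimethylsilyl)oxy]-6-(trimethylsilyl)hex-3-en-5-yn-1-yl]-2,9-dioxabicyclo[3.3.1]non-7-en-6-ol (C10 R, hydroxyl trans to O9 in the later diol)
Conditions: NaBH4, CeCl3·7H2O, MeOH, −78 °C
Reagents that add atoms: none
Why: Luche 1,2-reduction, in which hydride reaches C10 from the open face beside the one-atom O9 bridge and away from the C8–C7–O bridge, giving the pseudo-equatorial alcohol (C10 R).

Step 14
Reactants: 16 bridged allylic alcohol ketal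
Product: 19 (2R,4R,5R,8R,6Z)-8-ethyl-2-[(1S,3E)-1-[(tert-butyldimethylsilyl)oxy]-6-(trimethylsilyl)hex-3-en-5-yn-1-yl]-3,4,5,8-tetrahydro-2H-oxocine-4,5-diol, via C10 chlorophenylborinate 17 (not isolated), via oxocene phenylboronate 18 (not isolated)
Conditions: PhBCl2 (1.05 equiv), 4 Å MS, CH2Cl2, −78 °C; Et3SiH (3 equiv), −78 to −30 °C; then pinacol, Et2O, rt
Reagents that add atoms: none
Why: Proposed new method: PhBCl2 first borylates the only free hydroxyl (C10–OH, 17); its boron then binds the vicinal bridge oxygen O9 in a five-membered chelate, the antiperiplanar lone pair on the C7 oxygen pushes out the C13–O9 bond, the 1,3-dioxane ring (C13, O, C7, C8, C9, O9) becomes the eight-membered allylic oxocarbenium ion because C10–C11=C12 takes the place of O9 (six to eight atoms), and Et3SiH then delivers hydride to C13 (18). The closest known reaction types are the PhBCl2/Et3SiH reductive opening of cyclic acetals, the Lewis acid/silane cleavage of bridged bicyclic ketals that runs with inversion, and the silane reduction of eight-membered oxocarbenium ions to cis-2,8-disubstituted oxocanes; what is new is the covalent boron tether that chooses between the two ketal oxygens. The only ring that closes is the temporary 1,3,2-dioxaborolane (O9 to B, five-membered chelation); no bond of the oxocene is made, because the oxocene is released by cutting the one-atom bridge. The new stereocentre C13 is set by silane attack on the face opposite the departing O9–B group (inversion at the ketal carbon), which places ethyl cis to the C7 side chain (13R). The step needs O9 over O7 cleavage, secured by the C10–O–B tether (five- versus seven-membered chelate), by one equivalent of boron reagent and by the bulky C6 silyl ether beside O7; it needs 1,2- over 1,4-hydride transfer, which is usual for Ferrier-type allyl oxocarbenium ions; and it must not revert or aromatise to the furan, which the low nucleophilicity of the two boron-bound oxygens secures. The Z alkene and C6, C7, C9 and C10 are untouched.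

Step 15
Reactants: 19 oxocene diol
Product: 20 (2R,4R,5R,8R,6Z)-8-ethyl-2-[(1S,3E)-1-[(tert-butyldimethylsilyl)oxy]-6-(trimethylsilyl)hex-3-en-5-yn-1-yl]-3,4,5,8-tetrahydro-2H-oxocine-4,5-diyl diacetate
Conditions: Ac2O, pyridine, cat. DMAP, CH2Cl2, rt
Reagents that add atoms: acetic anhydride, CC(=O)OC(C)=O
Why: DMAP-catalysed acetylation of the two free secondary hydroxyls with retention at C9 and C10.

Step 16
Reactants: 20 silylated diacetate
Product: 21 (2R,4R,5R,8R,6Z)-8-ethyl-2-[(1S,3E)-1-hydroxyhex-3-en-5-yn-1-yl]-3,4,5,8-tetrahydro-2H-oxocine-4,5-diyl diacetate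
Conditions: TBAF, AcOH (1:1), THF, 0 °C to rt
Reagents that add atoms: none
Why: Buffered fluoride desilylation removes the O-TBS and C-TMS groups together, the acetic acid buffer protects the acetates, and the C6 hydroxyl is too far from them for acyl migration.

Step 17
Reactants: 21 C6 alcohol
Product: 22 target, (2R,4R,5R,8R,6Z)-2-[(1R,3E)-1-chlorohex-3-en-5-yn-1-yl]-8-ethyl-3,4,5,8-tetrahydro-2H-oxocine-4,5-diyl diacetate
Conditions: CCl4, P(n-C8H17)3, toluene, 70 °C
Reagents that add atoms: carbon tetrachloride, ClC(Cl)(Cl)Cl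
Why: Appel-type chlorination, in which SN2 displacement of the alkoxyphosphonium ion by chloride inverts C6 (S to R) and gives the syn chloro-ether array.

**Compound list**
1 | dimethyl (S)-malate | COC(=O)C[C@H](O)C(=O)OC | starting material
2 | methyl (S)-3,4-dihydroxybutanoate | COC(=O)C[C@H](O)CO | intermediate
3 | methyl (S)-3,4-bis[(tert-butyldimethylsilyl)oxy]butanoate | COC(=O)C[C@H](O[Si](C)(C)C(C)(C)C)CO[Si](C)(C)C(C)(C)C | intermediate
4 | (S)-3,4-bis[(tert-butyldimethylsilyl)oxy]butanal | O=CC[C@H](O[Si](C)(C)C(C)(C)C)CO[Si](C)(C)C(C)(C)C | intermediate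
5 | 3-bromo-1-(trimethylsilyl)prop-1-yne | C[Si](C)(C)C#CCBr | starting material
6 | diethyl [3-(trimethylsilyl)prop-2-yn-1-yl]phosphonate | CCOP(=O)(CC#C[Si](C)(C)C)OCC | intermediate
7 | (2S,4E)-1,2-bis[(tert-butyldimethylsilyl)oxy]-7-(trimethylsilyl)hept-4-en-6-yne | C[Si](C)(C)C#C/C=C/C[C@H](O[Si](C)(C)C(C)(C)C)CO[Si](C)(C)C(C)(C)C | intermediate
8 | (2S,4E)-2-[(tert-butyldimethylsilyl)oxy]-7-(trimethylsilyl)hept-4-en-6-yn-1-ol | C[Si](C)(C)C#C/C=C/C[C@H](O[Si](C)(C)C(C)(C)C)CO | intermediate
9 | (2S,4E)-2-[(tert-butyldimethylsilyl)oxy]-7-(trimethylsilyl)hept-4-en-6-ynal | C[Si](C)(C)C#C/C=C/C[C@H](O[Si](C)(C)C(C)(C)C)C=O | intermediate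
10 | 2-ethylfuran | CCc1ccco1 | starting material
11 | 1-(5-ethylfuran-2-yl)ethan-1-one | CCc1ccc(C(C)=O)o1 | intermediate
12 | aldol adduct (C6 S, C7 R) | C[Si](C)(C)C#C/C=C/C[C@H](O[Si](C)(C)C(C)(C)C)[C@H](O)CC(=O)c1ccc(CC)o1 | intermediate
13 | anti-1,3-diol (C6 S, C7 R, C9 R) | C[Si](C)(C)C#C/C=C/C[C@H](O[Si](C)(C)C(C)(C)C)[C@H](O)C[C@@H](O)c1ccc(CC)o1 | intermediate
14 | Achmatowicz pyranone hemiketal (anomers at C13) | C[Si](C)(C)C#C/C=C/C[C@H](O[Si](C)(C)C(C)(C)C)[C@H](O)C[C@H]1OC(O)(CC)C=CC1=O | intermediate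
15 | bridged enone ketal, 2,9-dioxabicyclo[3.3.1]non-7-en-6-one | C[Si](C)(C)C#C/C=C/C[C@H](O[Si](C)(C)C(C)(C)C)[C@H]2C[C@H]1O[C@@](CC)(O2)C=CC1=O | intermediate
16 | bridged allylic alcohol ketal (C10 R) | C[Si](C)(C)C#C/C=C/C[C@H](O[Si](C)(C)C(C)(C)C)[C@H]2C[C@H]1O[C@@](CC)(O2)C=C[C@H]1O | intermediate
17 | C10 O-chloro(phenyl)boryl derivative of 16 | C[Si](C)(C)C#C/C=C/C[C@H](O[Si](C)(C)C(C)(C)C)[C@H]2C[C@H]1O[C@@](CC)(O2)C=C[C@H]1OB(Cl)c3ccccc3 | intermediate
18 | oxocene C9,C10-phenylboronate | C[Si](C)(C)C#C/C=C/C[C@H](O[Si](C)(C)C(C)(C)C)[C@H]1C[C@H]2OB(c3ccccc3)O[C@@H]2/C=C\[C@@H](CC)O1 | intermediate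
19 | oxocene diol (C6 S, C7 R, C9 R, C10 R, C13 R) | C[Si](C)(C)C#C/C=C/C[C@H](O[Si](C)(C)C(C)(C)C)[C@H]1C[C@@H](O)[C@H](O)/C=C\[C@@H](CC)O1 | intermediate
20 | silylated oxocene diacetate | C[Si](C)(C)C#C/C=C/C[C@H](O[Si](C)(C)C(C)(C)C)[C@H]1C[C@@H](OC(C)=O)[C@H](OC(C)=O)/C=C\[C@@H](CC)O1 | intermediate
21 | C6 alcohol diacetate (C6 S) | C#C/C=C/C[C@H](O)[C@H]1C[C@@H](OC(C)=O)[C@H](OC(C)=O)/C=C\[C@@H](CC)O1 | intermediate
22 | CNP0268129.2 | C#C/C=C/C[C@@H](Cl)[C@H]1C[C@@H](OC(C)=O)[C@H](OC(C)=O)/C=C\[C@@H](CC)O1 | target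

**Step count and longest sequence**
- Total steps: 17.
- Longest linear sequence: 15 steps (1–3, 5–7, 9–17).

**Steps most likely to fail**

**Step 14.**
- What may go wrong: ionisation of the other ketal bond (C13–O7) to the six-membered pyranyl cation, conjugate hydride delivery, or collapse back to a furan.
- The fallback uses known chemistry, the hydroxy-dithioketal cyclisation developed for oxocenes, and blocks O9 outright. It sets out from 16 and returns at 19.
- EtSH with Zn(OTf)2 in CH2Cl2 opens the ketal to the acyclic Z-allylic dithioketal triol F1.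
- 2,2-Dimethoxypropane with PPTS ties the vicinal C9/C10 diol into the acetonide F2, so only the C7 hydroxyl stays free.
- NCS, AgNO3, 2,6-lutidine, SiO2 and 4 Å MS in MeCN close the eight-membered O,S-ketal F3, helped by the Z alkene.
- Ph3SnH with AIBN in toluene removes the ethylthio group to give the cis-oxocene acetonide F4.
- Aqueous AcOH then releases 19.

**Step 9.**
- What may go wrong: poor facial selectivity at the α-silyloxy aldehyde, or retro-aldol equilibration of the lithium aldolate.
- The fallback sets out from 11 and returns at 12.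
- TMSOTf with Et3N gives the silyl enol ether F5.
- A Mukaiyama aldol addition of F5 to 9 with BF3·OEt2 in CH2Cl2 at −78 °C follows. It has an open transition state, uses a non-chelating Lewis acid and is irreversible, so polar Felkin–Anh control should give the same 6,7-anti adduct 12.

**Step 17.**
- What may go wrong: participation of the ring oxygen through an oxiranium ion, which gives retention or ring-enlarged chloride, or elimination towards the enyne.
- The fallback sets out from 21 and returns at 22.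
- ClCH2SO2Cl with pyridine gives the chloromethanesulfonate F6.
- LiCl in DMF at rt displaces this very good leaving group by a plain SN2 reaction with inversion.

Further compounds
F1 | step 14 | acyclic (Z)-C13 diethyl dithioketal triol | C[Si](C)(C)C#C/C=C/C[C@H](O[Si](C)(C)C(C)(C)C)[C@H](O)C[C@@H](O)[C@H](O)/C=C\C(CC)(SCC)SCC
F2 | step 14 | C9,C10-acetonide of F1 with free C7 hydroxyl | C[Si](C)(C)C#C/C=C/C[C@H](O[Si](C)(C)C(C)(C)C)[C@H](O)C[C@H]1OC(C)(C)O[C@@H]1/C=C\C(CC)(SCC)SCC
F3 | step 14 | eight-membered O,S-ketal acetonide (either C13 epimer) | C[Si](C)(C)C#C/C=C/C[C@H](O[Si](C)(C)C(C)(C)C)[C@H]1C[C@H]2OC(C)(C)O[C@@H]2/C=C\C(CC)(SCC)O1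
F4 | step 14 | cis-oxocene C9,C10-acetonide | C[Si](C)(C)C#C/C=C/C[C@H](O[Si](C)(C)C(C)(C)C)[C@H]1C[C@H]2OC(C)(C)O[C@@H]2/C=C\[C@@H](CC)O1
F5 | step 9 | [1-(5-ethylfuran-2-yl)ethenyl]oxytrimethylsilane | C=C(O[Si](C)(C)C)c1ccc(CC)o1
F6 | step 17 | C6 chloromethanesulfonate of 21 | C#C/C=C/C[C@H](OS(=O)(=O)CCl)[C@H]1C[C@@H](OC(C)=O)[C@H](OC(C)=O)/C=C\[C@@H](CC)O1
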